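A flat tail on a progress curve does not show whether forward and back steps balance or whether the making of target has simply died away.

| flask | starting material | reagent | time |
|---|---|---|---|
| winter | 1.00 M | 1.00 M |  |
| noon | 0.400 M | 0.400 M |  |
| midnight | 1.00 M | 2.00 M |  |
| spring | 2.00 M | 1.00 M |  |
| autumn | 0.330 M | 0.500 M | 12 min |

| run | time / min | [target] / M |
|---|---|---|
| winter run | 2.4 | 0.109 |
| winter run | 4.8 | 0.165 |
| winter run | 7.2 | 0.192 |
| winter run | 9.6 | 0.203 |
| winter run | 12 | 0.213 |
| noon run | 2.4 | 0.028 |
| noon run | 4.8 | 0.049 |
| noon run | 7.2 | 0.056 |
| noon run | 9.6 | 0.066 |
| noon run | 12 | 0.067 |
| midnight run | 2.4 | 0.152 |
| midnight run | 4.8 | 0.231 |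
| midnight run | 7.2 | 0.266 |
| midnight run | 9.6 | 0.282 |
| midnight run | 12 | 0.293 |
| spring run | 2.4 | 0.166 |
| spring run | 4.8 | 0.251 |
| spring run | 7.2 | 0.285 |
| spring run | 9.6 | 0.306 |
| spring run | 12 | 0.314 |

(standard deviation of a reading: 0.003 M)

- Overall: starting material + reagent -> target.
- Constant volume, constant temperature.
- The analysis sees a species whether free or bound.
- "The second partner" is reagent.
- An order is taken over about fifteen percent of the charge, up and down.

- how the opening rate goes with [reagent] round the charge of the winter run: the exponent of the rate at two percent of starting material gone to target
- how the opening rate goes with [starting material] round the charge of the winter run: the exponent of the rate at two percent of starting material gone to target (one fixed amount of target, the same in the runs compared)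
- target in the autumn run at 12 min, as a share of the starting material charged

Two chemists dispute the stall. In the winter run, target stands at 21.3 % of the starting material charged by 12 min, and the last gains are small.

The first chemist holds that this is a balance, with one constant: target over the product of what remains of each partner. The winter run reads 0.344 M⁻¹. In the autumn run starting material is the limiting reagent, 0.330 M and so less than the 0.500 M of reagent. With that constant, autumn ends at 13.5 % of its charge.

The second chemist answers that the noon run reads 0.604 M⁻¹, more than the winter run, so one constant fits neither both runs nor the view. He holds that production runs on a clock, and he counts lifetimes. The lifetime is the time in which a run's gains shrink by a factor e, read from the first reading and the next gain: 3.60 min in the winter run, 3.67 min in the midnight run and 3.59 min in the spring run. The noon run reads 8.34 min, longer than the winter lifetime. After 3.33 winter lifetimes the winter run has made 96.4 % of the plateau its gains point to.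

The forecast is his side's number, on the ground “so the plateau tracks initial rate”: 20 % for autumn (range 18 % to 22 %), with orders 0.56 in reagent and 0.67 in starting material.

My own reckoning uses the 12 min readings. Going up from the winter charge, they give 0.460 in reagent and 0.560 in starting material. These exponents of the reading are lower than the forecast's orders of the rate, which are taken round the winter charge . Scaling the noon run with them puts autumn at 20.2 %.

The balance keeps the end of a run. The noon run's last gain, 0.250 % of its charge, is less than the scatter of 0.750 %, and over that last step neither view can be told from the other.

The simulation gives 20.4 % for autumn, more than the balance's share, with orders 0.57 and 0.54, the latter less than the forecast's.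

    starting material → intermediate (0.3000 min⁻¹)
    intermediate + reagent → target (1.176 M⁻¹ min⁻¹)
    intermediate → side product (1.146 min⁻¹)
    2 starting material ⇌ idle substrate dimer, settled at all times (0.8290 M⁻¹)
    2 starting material → homo dimer (0.6960 M⁻¹ min⁻¹)

Where equal target has been made, the spring run goes at 1.4 times the winter rate, while its 12 min reading is 1.47 times the winter reading. Counted in winter lifetimes, the 12 min reading of the midnight run stands 3.33 lifetimes in, at 96.4 % of its plateau. From that reading, the count puts target in the midnight run at a quarter of the charge at 6.23 min, and the midnight run reaches it at 5.78 min.

All runs were computed with constants of no real substance; the scatter is artificial.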